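**Retrosynthetic overview**
1. Target 8 ⇒ C2–OAc bond (a C–O bond that also sets the (R) centre): enantioselective anti-Markovnikov addition of acetic acid across the (E)-styrene 7.
2. 7 ⇒ aryl–alkenyl bond: Suzuki coupling of 3-bromo-5-methoxyphenol 5 with the (E)-alkenylboronate 6, made in the same flask from alkynol 3 and bis(pinacolato)diboron 4.
3. 3 ⇒ acetylide alkylation of 11-bromoundecan-1-ol 1 with lithium acetylide–ethylenediamine complex 2.
4. No ring is formed; the benzene ring is bought with 5, and no protecting groups are used.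

Assumption: the sense of induction of the new chiral catalyst in step 3 cannot be predicted, so it is to be established on the first run; the two enantiomers of the anion are equally accessible.

Catalyst for step 3 (called Acr·IDPi below): the salt of the 3,6-di-tert-butyl-10-phenyl-9-(2,4,6-trimethylphenyl)acridinium cation with a chiral imidodiphosphorimidate anion. The anion is built from two 3,3'-bis[3,5-bis(trifluoromethyl)phenyl]-1,1'-binaphthalene-2,2'-diol units of the same configuration and carries a trifluoromethanesulfonyl group on each outer nitrogen. It is made once by anion exchange from the acridinium tetrafluoroborate.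

**Step 1**
Reactants: 1 11-bromoundecan-1-ol; 2 lithium acetylide–ethylenediamine complex
Product: 3 tridec-12-yn-1-ol
Conditions: LiC≡CH·H2NCH2CH2NH2 (3 equiv), DMSO, 10 °C to rt, 3 h; then H2O
Reagents that add atoms: lithium acetylide–ethylenediamine complex, [Li+].[C-]#C.NCCN
Why: SN2 alkylation of an acetylide; one equivalent of reagent turns the alcohol into its lithium alkoxide, which in DMSO is much less nucleophilic toward the primary bromide than the acetylide, and the product stays as its acetylide salt until the quench, so the triple bond does not migrate.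

**Step 2**
Reactants: 3 tridec-12-yn-1-ol (1.3 equiv); 4 bis(pinacolato)diboron; 5 3-bromo-5-methoxyphenol (1.0 equiv)
Product: 7 3-[(1E)-13-hydroxytridec-1-en-1-yl]-5-methoxyphenol, via (E)-alkenylboronate 6 (not isolated)
Conditions: B2pin2 (1.25 equiv), CuCl (5 mol%), Xantphos (5 mol%), NaOtBu (10 mol%), MeOH (2 equiv), THF, rt, 3 h; then 5, Pd(dppf)Cl2 (3 mol%), aq K3PO4 (3 equiv), 65 °C, 12 h, N2
Reagents that add atoms: 3-bromo-5-methoxyphenol, COc1cc(O)cc(Br)c1 (bis(pinacolato)diboron, CC1(C)OB(OC1(C)C)B1OC(C)(C)C(C)(C)O1, puts boron only into 6 and no atom into 7)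
Why: copper-catalysed protoboration (syn borylcupration, then protonation by MeOH) gives the linear (E)-alkenyl pinacol boronate and tolerates the free alcohol, and Suzuki–Miyaura coupling at zerovalent palladium joins it to the aryl bromide with retention of the alkene geometry.

**Step 3**
Reactants: 7 3-[(1E)-13-hydroxytridec-1-en-1-yl]-5-methoxyphenol
Product: 8 (2R)-13-hydroxy-1-(3-hydroxy-5-methoxyphenyl)tridecan-2-yl acetate
Conditions: AcOH (10 equiv), Acr·IDPi (2.5 mol%, chiral anion of the sense that gives the (R)-acetate), PhSSPh (10 mol%), degassed CH2Cl2 (0.05 M), 450 nm LEDs, −40 °C, 24 h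
Reagents that add atoms: acetic acid, CC(=O)O
Why: Proposed new method: counteranion-directed photoredox anti-Markovnikov hydroacetoxylation, in which the excited acridinium oxidises the electron-rich styrene to its radical cation, whose only counterion is the confined chiral IDPi anion; neutral AcOH, hydrogen-bonded in the anion pocket, attacks one face of the homobenzylic alkene carbon (the position that leaves the stabilised benzylic radical), forming the C2–O bond and setting the (R) centre; the anion takes the proton, PhSH (from PhSSPh) gives a hydrogen atom to the benzylic radical, and PhS• reoxidises the acridinyl radical and returns the proton as thiolate, closing both cycles, so the whole of the acetic acid molecule ends up in the product and nothing is lost; no Brønsted base is present, so the phenol radical cation is not drained to a phenoxyl radical, and the tenfold excess of AcOH outcompetes the remote primary alcohol; the closest known reactions are the racemic acridinium/thiol-cocatalysed anti-Markovnikov hydroacyloxylation of β-alkylstyrenes and the chiral-IDPi-anion-controlled cyclopropanation of styrene radical cations.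

**Compound list**
1 | 11-bromoundecan-1-ol | OCCCCCCCCCCCBr | starting material
2 | lithium acetylide–ethylenediamine complex | [Li+].[C-]#C.NCCN | starting material
3 | tridec-12-yn-1-ol | OCCCCCCCCCCCC#C | intermediate
4 | bis(pinacolato)diboron | CC1(C)OB(OC1(C)C)B1OC(C)(C)C(C)(C)O1 | starting material
5 | 3-bromo-5-methoxyphenol | COc1cc(O)cc(Br)c1 | starting material
6 | (12E)-13-(4,4,5,5-tetramethyl-1,3,2-dioxaborolan-2-yl)tridec-12-en-1-ol | CC1(C)OB(OC1(C)C)/C=C/CCCCCCCCCCCO | intermediate (not isolated)
7 | 3-[(1E)-13-hydroxytridec-1-en-1-yl]-5-methoxyphenol | COc1cc(O)cc(/C=C/CCCCCCCCCCCO)c1 | intermediate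
8 | (2R)-13-hydroxy-1-(3-hydroxy-5-methoxyphenyl)tridecan-2-yl acetate | COc1cc(O)cc(C[C@@H](CCCCCCCCCCCO)OC(C)=O)c1 | target

**Total step count:** 3. **Longest linear sequence:** 3 steps (1 → 3 → 7 → 8).

**Steps most likely to fail, with fallbacks**

Step 3 (the new reaction). The risks are modest enantioselectivity, unproductive oxidation of the free phenol or of the electron-rich arene of the product, and attack of the radical cation outside the chiral pocket. The fallback uses known chemistry, sets out from 7 and comes back at 8. Both hydroxyls are silylated (i-Pr3SiCl, imidazole, DMF) to give [3-methoxy-5-[(1E)-13-[tri(propan-2-yl)silyloxy]tridec-1-en-1-yl]phenoxy]tri(propan-2-yl)silane F1. Shi epoxidation follows, with 1,2:4,5-di-O-isopropylidene-β-D-erythro-2,3-hexodiulo-2,6-pyranose (30 mol%), KHSO5 (as 2KHSO5·KHSO4·K2SO4) and K2CO3 in MeCN/dimethoxymethane/aqueous buffer at pH 10.5 and 0 °C. It gives (2R,3R)-2-[3-methoxy-5-[tri(propan-2-yl)silyloxy]phenyl]-3-[11-[tri(propan-2-yl)silyloxy]undecyl]oxirane F2, the same facial sense as for trans-β-methylstyrene. Hydrogenolysis of the benzylic C–O bond only (H2, Pd/C, EtOAc, rt) leaves the C2–O bond untouched and gives (2R)-1-[3-methoxy-5-[tri(propan-2-yl)silyloxy]phenyl]-13-[tri(propan-2-yl)silyloxy]tridecan-2-ol F3. Acetylation (Ac2O, Et3N, 4-(dimethylamino)pyridine, CH2Cl2) gives (2R)-1-[3-methoxy-5-[tri(propan-2-yl)silyloxy]phenyl]-13-[tri(propan-2-yl)silyloxy]tridecan-2-yl acetate F4. Buffered desilylation (Bu4NF/AcOH 1:1, THF) then delivers 8 without acetate loss or migration.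

Step 2. The risks are incomplete regiocontrol in the protoboration and sluggish coupling of the electron-rich phenoxide bromide in the one-pot format. The fallback sets out from 3 and 5 and comes back at 7. Copper-free Sonogashira coupling (Pd(MeCN)2Cl2, XPhos, Cs2CO3, MeCN, 80 °C) gives 3-(13-hydroxytridec-1-yn-1-yl)-5-methoxyphenol F5. Lindlar semihydrogenation (H2, Pd/CaCO3 poisoned with Pb(OAc)2, quinoline, EtOAc) gives 3-[(1Z)-13-hydroxytridec-1-en-1-yl]-5-methoxyphenol F6. Thiyl-radical equilibration (PhSSPh 5 mol%, 400 nm light, EtOAc, rt) converts it to the thermodynamically favoured (E)-alkene 7, and residual Z isomer is removed on AgNO3-impregnated silica.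

Step 1. The risk is that the lithium alkoxide of 1 competes as a nucleophile (ether oligomers) or that elimination lowers the yield. The fallback sets out from 1 and comes back at 3. The alcohol is masked with 3,4-dihydro-2H-pyran and pyridinium p-toluenesulfonate in CH2Cl2 to give 2-[(11-bromoundecyl)oxy]oxane F7. Alkylation of LiC≡CH·H2NCH2CH2NH2 in DMSO gives 2-(tridec-12-yn-1-yloxy)oxane F8. Methanolysis (p-toluenesulfonic acid cat., MeOH, rt) returns 3.

**Further compounds**
F1 | step 3 | [3-methoxy-5-[(1E)-13-[tri(propan-2-yl)silyloxy]tridec-1-en-1-yl]phenoxy]tri(propan-2-yl)silane | COc1cc(O[Si](C(C)C)(C(C)C)C(C)C)cc(/C=C/CCCCCCCCCCCO[Si](C(C)C)(C(C)C)C(C)C)c1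
F2 | step 3 | (2R,3R)-2-[3-methoxy-5-[tri(propan-2-yl)silyloxy]phenyl]-3-[11-[tri(propan-2-yl)silyloxy]undecyl]oxirane | COc1cc(O[Si](C(C)C)(C(C)C)C(C)C)cc([C@H]2O[C@@H]2CCCCCCCCCCCO[Si](C(C)C)(C(C)C)C(C)C)c1
F3 | step 3 | (2R)-1-[3-methoxy-5-[tri(propan-2-yl)silyloxy]phenyl]-13-[tri(propan-2-yl)silyloxy]tridecan-2-ol | COc1cc(O[Si](C(C)C)(C(C)C)C(C)C)cc(C[C@@H](CCCCCCCCCCCO[Si](C(C)C)(C(C)C)C(C)C)O)c1
F4 | step 3 | (2R)-1-[3-methoxy-5-[tri(propan-2-yl)silyloxy]phenyl]-13-[tri(propan-2-yl)silyloxy]tridecan-2-yl acetate | COc1cc(O[Si](C(C)C)(C(C)C)C(C)C)cc(C[C@@H](CCCCCCCCCCCO[Si](C(C)C)(C(C)C)C(C)C)OC(C)=O)c1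
F5 | step 2 | 3-(13-hydroxytridec-1-yn-1-yl)-5-methoxyphenol | COc1cc(O)cc(C#CCCCCCCCCCCCO)c1
F6 | step 2 | 3-[(1Z)-13-hydroxytridec-1-en-1-yl]-5-methoxyphenol | COc1cc(O)cc(/C=C\CCCCCCCCCCCO)c1
F7 | step 1 | 2-[(11-bromoundecyl)oxy]oxane | BrCCCCCCCCCCCOC1CCCCO1
F8 | step 1 | 2-(tridec-12-yn-1-yloxy)oxane | C#CCCCCCCCCCCCOC1CCCCO1
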